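**Retrosynthetic overview**
1. The target is a cis-fused hexahydronaphthalene (ring A: C4a–C5=C6–C7–C8–C8a; ring B: C1–C2=C3–C4–C4a–C8a) that carries, through an (E)-propenyl linker on C4, a trans-1,4-disubstituted cyclohexane (ring C).
2. Ring C is cut at both C–C bonds of its carboxyl-bearing carbon ([5+1]). That carbon is α to CO2H, so it can enter as dimethyl malonate. Ring C also has a local mirror plane through its C1 and C4 with two identical CH2CH2 arms, so one symmetric 1,5-dibromide is the only partner needed, and the trans (diequatorial) acid is the thermodynamic one.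
3. Ring B is a cyclohexene whose C2=C3 bond lies opposite the C4a–C8a bond, with the ester on quaternary C4a. This Diels–Alder retron gives a ring-A cyclohexa-1,5-diene-1-carboxylate (C16) and an (E,E)-triene bearing the two bromoethyl arms (C13).
4. Both events are run in one flask as a three-component union (dienoate + triene + malonate); the extra malonate ester is removed afterwards.
5. Order of ring formation: ring A (step 1, Michael/aldol from (S)-citronellal), ring B (step 9, cycloaddition), ring C (step 9, closed last).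

Key step: step 9

Remark: names use the hexahydronaphthalene numbering given above (C4a = ester-bearing ring-fusion carbon, C8a = ring-fusion CH, C7 = CH carrying the heptenyl chain); the target SMILES is read as cis-fused in the decalin and trans-1,4 in ring C.

**Step 1**
Reactants: 1 (S)-citronellal [(3S)-3,7-dimethyloct-6-enal]; 2 methyl vinyl ketone (but-3-en-2-one)
Product: 5 (4R)-4-[(2S)-6-methylhept-5-en-2-yl]cyclohex-2-en-1-one, via keto aldehyde 3 (not isolated), via aldol 4 (not isolated)
Conditions: (R)-α,α-diphenylprolinol trimethylsilyl ether (10 mol%), ethyl 3,4-dihydroxybenzoate (20 mol%), neat, 4 °C; then LiOH, iPrOH, rt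
Reagents that add atoms: none
Why: Enamine-catalysed Michael addition followed by hydroxide-mediated intramolecular aldol condensation (Robinson-type annulation) should give the 4-substituted cyclohexenone; the ring stereocentre is set by the catalyst, whose bulky diphenyl(silyloxy)methyl group shields one face of the (E)-enamine (the (R)-catalyst is chosen to give 4R), and the side-chain stereocentre is carried over from (S)-citronellal.

**Step 2**
Reactants: 5 (4R)-4-[(2S)-6-methylhept-5-en-2-yl]cyclohex-2-en-1-one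
Product: 7 (4R)-4-[(2S)-6-methylhept-5-en-2-yl]cyclohexa-1,5-dien-1-yl trifluoromethanesulfonate, via lithium dienolate 6 (not isolated)
Conditions: LiN(iPr)2, THF, −78 °C; then PhNTf2, −78 °C to rt
Reagents that add atoms: N-phenylbis(trifluoromethanesulfonimide), O=S(=O)(N(c1ccccc1)S(=O)(=O)C(F)(F)F)C(F)(F)F
Why: Kinetic deprotonation at the α′-CH2 gives the cross-conjugated dienolate, which is O-sulfonylated (enol triflate formation); the γ-stereocentre is not touched.

**Step 3**
Reactants: 7 (4R)-4-[(2S)-6-methylhept-5-en-2-yl]cyclohexa-1,5-dien-1-yl trifluoromethanesulfonate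
Product: 8 methyl (4R)-4-[(2S)-6-methylhept-5-en-2-yl]cyclohexa-1,5-diene-1-carboxylate
Conditions: Pd(OAc)2 (5 mol%), PPh3, CO (1 atm), MeOH, Et3N, DMF, rt
Reagents that add atoms: carbon monoxide, [C-]#[O+]; methanol, CO
Why: Pd(OAc)2/PPh3-catalysed alkoxycarbonylation of an alkenyl triflate (oxidative addition to zerovalent palladium, CO insertion, methanolysis) should give the dienoate without touching the stereocentres.

**Step 4**
Reactants: 9 4-ethynyloxane (4-ethynyltetrahydro-2H-pyran)
Product: 11 4-[(1E)-1-iodoprop-1-en-2-yl]oxane, via alkenylalane 10 (not isolated)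
Conditions: Me3Al, Cp2ZrCl2 (25 mol%), CH2Cl2, 0 °C to rt; then I2, THF, −30 °C
Reagents that add atoms: trimethylaluminium, C[Al](C)C; iodine, II
Why: Cp2ZrCl2-catalysed syn-carboalumination of the terminal alkyne (Negishi carboalumination) places the methyl group on the internal carbon, and iododealumination with retention should give the (E)-iodoalkene.

**Step 5**
Reactants: 11 4-[(1E)-1-iodoprop-1-en-2-yl]oxane
Product: 12 (4E)-3-(2-bromoethyl)-5-iodo-4-methylpent-4-en-1-ol (racemic)
Conditions: BBr3 (0.4 equiv), CH2Cl2, −20 °C to rt; then aq. NaHCO3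
Reagents that add atoms: boron tribromide, BrB(Br)Br
Why: Lewis-acid ether cleavage (O-coordination, then SN2 opening by bromide at a CH2–O carbon) of the symmetric oxane can give only one bromo alcohol, and the iodoalkene should survive at this temperature.

**Step 6**
Reactants: 12 (4E)-3-(2-bromoethyl)-5-iodo-4-methylpent-4-en-1-ol
Product: 13 (1E)-5-bromo-3-(2-bromoethyl)-1-iodo-2-methylpent-1-ene
Conditions: CBr4, PPh3, CH2Cl2, 0 °C
Reagents that add atoms: carbon tetrabromide, BrC(Br)(Br)Br
Why: The Appel reaction should convert the primary alcohol into the second primary bromide under neutral conditions, before the bromo alcohol can re-close to the oxane.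

**Step 7**
Reactants: 14 2-methylbut-1-en-3-yne; 15 pinacolborane
Product: 16 4,4,5,5-tetramethyl-2-[(1E)-3-methylbuta-1,3-dien-1-yl]-1,3,2-dioxaborolane
Conditions: Cp2ZrHCl (5 mol%), Et3N (10 mol%), neat, 40 °C
Reagents that add atoms: none
Why: Cp2ZrHCl-catalysed syn-hydroboration of the terminal alkyne places boron on the terminal carbon and should give the (E)-dienylboronate, leaving the 1,1-disubstituted alkene untouched.

**Step 8**
Reactants: 13 (1E)-5-bromo-3-(2-bromoethyl)-1-iodo-2-methylpent-1-ene; 16 4,4,5,5-tetramethyl-2-[(1E)-3-methylbuta-1,3-dien-1-yl]-1,3,2-dioxaborolane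
Product: 17 (3E,5E)-9-bromo-7-(2-bromoethyl)-2,6-dimethylnona-1,3,5-triene
Conditions: Pd(PPh3)4 (5 mol%), K3PO4, THF/H2O, 45 °C
Reagents that add atoms: none
Why: Suzuki–Miyaura coupling proceeds with retention at both alkenes and should give the (3E,5E)-triene; the primary alkyl bromides should be inert toward zerovalent palladium with triphenylphosphine at this temperature.

**Step 9**
Reactants: 8 methyl (4R)-4-[(2S)-6-methylhept-5-en-2-yl]cyclohexa-1,5-diene-1-carboxylate; 17 (3E,5E)-9-bromo-7-(2-bromoethyl)-2,6-dimethylnona-1,3,5-triene; 18 dimethyl malonate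
Product: 21 methyl (4S,4aR,7R,8aR)-4-{(1E)-2-[4,4-bis(methoxycarbonyl)cyclohexyl]prop-1-en-1-yl}-2-methyl-7-[(2S)-6-methylhept-5-en-2-yl]-1,4,4a,7,8,8a-hexahydronaphthalene-4a-carboxylate, via Diels–Alder adduct 19 (not isolated), via bromo malonate 20 (not isolated)
Conditions: 8 (1.0 equiv), 17 (1.3 equiv), Me2AlCl (1.2 equiv), toluene, −30 to 0 °C; then MeOH (quench), dimethyl malonate (1.5 equiv), Cs2CO3, NaI (cat.), DMF, 60 °C, same flask
Reagents that add atoms: none
Why: The Me2AlCl-bound dienoate 8 reacts at its ester-bearing C1=C2 bond with the s-cis terminal diene (C1–C4) of 17 in a concerted, asynchronous [4+2] cycloaddition (closest known type: Lewis-acid Diels–Alder reaction of α-substituted acrylates and 2-alkoxycarbonyl-1,3-dienes with 1,3-dienes), and the dibromide 19 is then closed by twofold malonate alkylation (closest known type: Perkin cycloalkylation of malonates with 1,5-dihalides). Ring B closes by intermolecular [4+2] (bonds C4–C4a and C1–C8a), and ring C closes last by an intermolecular SN2 step to 20 followed by a 6-exo-tet SN2 step. C4a and C8a are set cis by suprafacial addition to the ring-A alkene on the face anti to the heptenyl side chain (substrate control by the existing ring stereocentre, as in additions to 5-substituted cyclohexenones). C4 is set by the ester-endo transition state together with the E geometry of the diene terminus, which places the propenyl chain cis to the ester. Regiochemistry follows the ortho/para rule, because the 1-alkenyl and the 3-methyl group of the diene both raise the coefficient at its CH2 terminus, which bonds to the β-carbon of the enoate; the internal diene of 17 stays out because its s-cis form would put the C6 methyl group inside. Ring B is formed before ring C because malonate and base are added only once 8 is consumed, and ring C carries no stereocentre at this stage since its C1 lies on a local mirror plane and C4 bears two identical esters.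

**Step 10**
Reactants: 21 methyl (4S,4aR,7R,8aR)-4-{(1E)-2-[4,4-bis(methoxycarbonyl)cyclohexyl]prop-1-en-1-yl}-2-methyl-7-[(2S)-6-methylhept-5-en-2-yl]-1,4,4a,7,8,8a-hexahydronaphthalene-4a-carboxylate
Product: 23 methyl (4S,4aR,7R,8aR)-4-{(1E)-2-[trans-4-(methoxycarbonyl)cyclohexyl]prop-1-en-1-yl}-2-methyl-7-[(2S)-6-methylhept-5-en-2-yl]-1,4,4a,7,8,8a-hexahydronaphthalene-4a-carboxylate, via cis ester 22 (not isolated)
Conditions: LiCl, H2O, DMSO, 150 °C; then NaOMe, MeOH, 65 °C
Reagents that add atoms: none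
Why: Krapcho dealkoxycarbonylation removes the activating ester, and methoxide then equilibrates the remaining ester through its enolate toward the more stable diequatorial trans-1,4 isomer; the angular ester has no α-hydrogen and stays unchanged, and cis ester separated by chromatography can be resubjected.

**Step 11**
Reactants: 23 methyl (4S,4aR,7R,8aR)-4-{(1E)-2-[trans-4-(methoxycarbonyl)cyclohexyl]prop-1-en-1-yl}-2-methyl-7-[(2S)-6-methylhept-5-en-2-yl]-1,4,4a,7,8,8a-hexahydronaphthalene-4a-carboxylate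
Product: 24 (4S,4aR,7R,8aR)-4-[(1E)-2-(trans-4-carboxycyclohexyl)prop-1-en-1-yl]-2-methyl-7-[(2S)-6-methylhept-5-en-2-yl]-1,4,4a,7,8,8a-hexahydronaphthalene-4a-carboxylic acid (target)
Conditions: LiI, pyridine, reflux; then 1 M HCl
Reagents that add atoms: none
Why: Iodide cleaves both methyl esters by SN2 attack at the O-methyl carbon (nucleophilic ester dealkylation), which does not depend on access to the hindered angular acyl carbon, and acidification should release the diacid with all stereocentres untouched.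

**Compound list**
1 | (S)-citronellal, (3S)-3,7-dimethyloct-6-enal | CC(C)=CCC[C@H](C)CC=O | starting material
2 | methyl vinyl ketone (but-3-en-2-one) | CC(=O)C=C | starting material
3 | (2R)-2-[(2S)-6-methylhept-5-en-2-yl]-5-oxohexanal | CC(C)=CCC[C@H](C)[C@@H](CCC(C)=O)C=O | intermediate
4 | (4R)-3-hydroxy-4-[(2S)-6-methylhept-5-en-2-yl]cyclohexan-1-one (carbinol configuration not defined) | CC(C)=CCC[C@H](C)[C@@H]1C(O)CC(=O)CC1 | intermediate
5 | (4R)-4-[(2S)-6-methylhept-5-en-2-yl]cyclohex-2-en-1-one | CC(C)=CCC[C@H](C)[C@@H]1C=CC(=O)CC1 | intermediate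
6 | lithium (4R)-4-[(2S)-6-methylhept-5-en-2-yl]cyclohexa-1,5-dien-1-olate | CC(C)=CCC[C@H](C)[C@@H]1C=CC(O[Li])=CC1 | intermediate
7 | (4R)-4-[(2S)-6-methylhept-5-en-2-yl]cyclohexa-1,5-dien-1-yl trifluoromethanesulfonate | CC(C)=CCC[C@H](C)[C@@H]1C=CC(OS(=O)(=O)C(F)(F)F)=CC1 | intermediate
8 | methyl (4R)-4-[(2S)-6-methylhept-5-en-2-yl]cyclohexa-1,5-diene-1-carboxylate | CC(C)=CCC[C@H](C)[C@@H]1C=CC(C(=O)OC)=CC1 | intermediate
9 | 4-ethynyloxane (4-ethynyltetrahydro-2H-pyran) | C#CC1CCOCC1 | starting material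
10 | dimethyl[(1E)-2-(oxan-4-yl)prop-1-en-1-yl]alumane | C[Al](C)/C=C(\C)C1CCOCC1 | intermediate
11 | 4-[(1E)-1-iodoprop-1-en-2-yl]oxane | I/C=C(\C)C1CCOCC1 | intermediate
12 | (4E)-3-(2-bromoethyl)-5-iodo-4-methylpent-4-en-1-ol (racemic) | OCCC(CCBr)/C(C)=C/I | intermediate
13 | (1E)-5-bromo-3-(2-bromoethyl)-1-iodo-2-methylpent-1-ene | BrCCC(CCBr)/C(C)=C/I | intermediate
14 | 2-methylbut-1-en-3-yne | CC(=C)C#C | starting material
15 | pinacolborane (4,4,5,5-tetramethyl-1,3,2-dioxaborolane) | [H]B1OC(C)(C)C(C)(C)O1 | starting material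
16 | 4,4,5,5-tetramethyl-2-[(1E)-3-methylbuta-1,3-dien-1-yl]-1,3,2-dioxaborolane | CC(=C)/C=C/B1OC(C)(C)C(C)(C)O1 | intermediate
17 | (3E,5E)-9-bromo-7-(2-bromoethyl)-2,6-dimethylnona-1,3,5-triene | CC(=C)/C=C/C=C(\C)C(CCBr)CCBr | intermediate
18 | dimethyl malonate | COC(=O)CC(=O)OC | starting material
19 | methyl (4S,4aR,7R,8aR)-4-[(1E)-5-bromo-3-(2-bromoethyl)-2-methylpent-1-en-1-yl]-2-methyl-7-[(2S)-6-methylhept-5-en-2-yl]-1,4,4a,7,8,8a-hexahydronaphthalene-4a-carboxylate | CC(C)=CCC[C@H](C)[C@@H]1C=C[C@]2(C(=O)OC)[C@@H](CC(C)=C[C@H]2/C=C(\C)C(CCBr)CCBr)C1 | intermediate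
20 | methyl (4S,4aR,7R,8aR)-4-[(1E)-3-(2-bromoethyl)-6,6-bis(methoxycarbonyl)-2-methylhex-1-en-1-yl]-2-methyl-7-[(2S)-6-methylhept-5-en-2-yl]-1,4,4a,7,8,8a-hexahydronaphthalene-4a-carboxylate (side-chain CH epimers) | CC(C)=CCC[C@H](C)[C@@H]1C=C[C@]2(C(=O)OC)[C@@H](CC(C)=C[C@H]2/C=C(\C)C(CCBr)CCC(C(=O)OC)C(=O)OC)C1 | intermediate
21 | methyl (4S,4aR,7R,8aR)-4-{(1E)-2-[4,4-bis(methoxycarbonyl)cyclohexyl]prop-1-en-1-yl}-2-methyl-7-[(2S)-6-methylhept-5-en-2-yl]-1,4,4a,7,8,8a-hexahydronaphthalene-4a-carboxylate | CC(C)=CCC[C@H](C)[C@@H]1C=C[C@]2(C(=O)OC)[C@@H](CC(C)=C[C@H]2/C=C(\C)C2CCC(C(=O)OC)(C(=O)OC)CC2)C1 | intermediate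
22 | methyl (4S,4aR,7R,8aR)-4-{(1E)-2-[cis-4-(methoxycarbonyl)cyclohexyl]prop-1-en-1-yl}-2-methyl-7-[(2S)-6-methylhept-5-en-2-yl]-1,4,4a,7,8,8a-hexahydronaphthalene-4a-carboxylate | CC(C)=CCC[C@H](C)[C@@H]1C=C[C@]2(C(=O)OC)[C@@H](CC(C)=C[C@H]2/C=C(\C)[C@H]2CC[C@@H](C(=O)OC)CC2)C1 | intermediate
23 | methyl (4S,4aR,7R,8aR)-4-{(1E)-2-[trans-4-(methoxycarbonyl)cyclohexyl]prop-1-en-1-yl}-2-methyl-7-[(2S)-6-methylhept-5-en-2-yl]-1,4,4a,7,8,8a-hexahydronaphthalene-4a-carboxylate | CC(C)=CCC[C@H](C)[C@@H]1C=C[C@]2(C(=O)OC)[C@@H](CC(C)=C[C@H]2/C=C(\C)[C@H]2CC[C@H](C(=O)OC)CC2)C1 | intermediate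
24 | (4S,4aR,7R,8aR)-4-[(1E)-2-(trans-4-carboxycyclohexyl)prop-1-en-1-yl]-2-methyl-7-[(2S)-6-methylhept-5-en-2-yl]-1,4,4a,7,8,8a-hexahydronaphthalene-4a-carboxylic acid | CC(C)=CCC[C@H](C)[C@@H]1C=C[C@]2(C(=O)O)[C@@H](CC(C)=C[C@H]2/C=C(\C)[C@H]2CC[C@H](C(=O)O)CC2)C1 | target

**Step count and risks**
Total steps: 11. Longest linear sequence: 7 steps (steps 4, 5, 6, 8, 9, 10, 11, from 4-ethynyloxane).

Step 9. The cycloaddition may stall at the trisubstituted enoate, so that self-dimerisation of 8 or Lewis-acid-induced oligomerisation of 17 takes over, or it may proceed with poor endo and facial selectivity; aluminium residues may also slow the double alkylation. The fallback raises the dienophile to the aldehyde oxidation level and separates the two events. Setting out from 7, formylation (Pd(PPh3)4, CO, Bu3SnH, THF, 50 °C) would give (4R)-4-[(2S)-6-methylhept-5-en-2-yl]cyclohexa-1,5-diene-1-carbaldehyde F1. This more electrophilic enal should add 17 with Me2AlCl at −78 °C to give the angular 4a-carbaldehyde F2. Pinnick oxidation (NaClO2, NaH2PO4, 2-methylbut-2-ene) would give the 4a-carboxylic acid F3, and methylation with trimethylsilyldiazomethane comes back to the route at 19, now isolated and purified. Compound 19 is then cyclised with dimethyl malonate, Cs2CO3 and NaI in DMF as a separate operation to give 21.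

Step 10. Prolonged heating at 150 °C may trigger sigmatropic reorganisation of the 1,2-dialkenyl array on ring B or partial loss of the angular ester before the geminal ester has gone. The fallback replaces the thermal step by a radical decarboxylation at room temperature. Setting out from 21, mono-saponification (KOH, 1 equiv, MeOH/H2O, rt) would give the malonic half acid F4. Coupling with N-hydroxypyridine-2-thione (DCC, CH2Cl2, dark) would give the Barton ester F5. Visible-light photolysis with t-BuSH should give the 22/23 mixture, which is equilibrated with NaOMe in MeOH as before, so that the route is rejoined at 23.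

Step 11. Dealkylation of the neopentyl-type angular ester may remain incomplete, and forcing it may cause double-bond migration. The fallback is a reduction–oxidation detour. Setting out from 23, LiAlH4 (THF, reflux) would reduce both esters to the diol F6. Dess–Martin periodinane (NaHCO3, CH2Cl2) would give the dialdehyde F7, whose ring-C formyl group stays in the favoured equatorial trans position. Pinnick oxidation (NaClO2, NaH2PO4, 2-methylbut-2-ene) would then give 24.

**Further compounds**
F1 | step 9 | (4R)-4-[(2S)-6-methylhept-5-en-2-yl]cyclohexa-1,5-diene-1-carbaldehyde | CC(C)=CCC[C@H](C)[C@@H]1C=CC(C=O)=CC1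
F2 | step 9 | (4S,4aR,7R,8aR)-4-[(1E)-5-bromo-3-(2-bromoethyl)-2-methylpent-1-en-1-yl]-2-methyl-7-[(2S)-6-methylhept-5-en-2-yl]-1,4,4a,7,8,8a-hexahydronaphthalene-4a-carbaldehyde | CC(C)=CCC[C@H](C)[C@@H]1C=C[C@]2(C=O)[C@@H](CC(C)=C[C@H]2/C=C(\C)C(CCBr)CCBr)C1
F3 | step 9 | (4S,4aR,7R,8aR)-4-[(1E)-5-bromo-3-(2-bromoethyl)-2-methylpent-1-en-1-yl]-2-methyl-7-[(2S)-6-methylhept-5-en-2-yl]-1,4,4a,7,8,8a-hexahydronaphthalene-4a-carboxylic acid | CC(C)=CCC[C@H](C)[C@@H]1C=C[C@]2(C(=O)O)[C@@H](CC(C)=C[C@H]2/C=C(\C)C(CCBr)CCBr)C1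
F4 | step 10 | methyl (4S,4aR,7R,8aR)-4-{(1E)-2-[4-carboxy-4-(methoxycarbonyl)cyclohexyl]prop-1-en-1-yl}-2-methyl-7-[(2S)-6-methylhept-5-en-2-yl]-1,4,4a,7,8,8a-hexahydronaphthalene-4a-carboxylate | CC(C)=CCC[C@H](C)[C@@H]1C=C[C@]2(C(=O)OC)[C@@H](CC(C)=C[C@H]2/C=C(\C)C2CCC(C(=O)O)(C(=O)OC)CC2)C1
F5 | step 10 | methyl (4S,4aR,7R,8aR)-4-{(1E)-2-[4-(methoxycarbonyl)-4-{[(2-sulfanylidenepyridin-1(2H)-yl)oxy]carbonyl}cyclohexyl]prop-1-en-1-yl}-2-methyl-7-[(2S)-6-methylhept-5-en-2-yl]-1,4,4a,7,8,8a-hexahydronaphthalene-4a-carboxylate | CC(C)=CCC[C@H](C)[C@@H]1C=C[C@]2(C(=O)OC)[C@@H](CC(C)=C[C@H]2/C=C(\C)C2CCC(C(=O)ON3C=CC=CC3=S)(C(=O)OC)CC2)C1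
F6 | step 11 | [(4S,4aR,7R,8aR)-4-{(1E)-2-[trans-4-(hydroxymethyl)cyclohexyl]prop-1-en-1-yl}-2-methyl-7-[(2S)-6-methylhept-5-en-2-yl]-1,4,4a,7,8,8a-hexahydronaphthalen-4a-yl]methanol | CC(C)=CCC[C@H](C)[C@@H]1C=C[C@]2(CO)[C@@H](CC(C)=C[C@H]2/C=C(\C)[C@H]2CC[C@H](CO)CC2)C1
F7 | step 11 | (4S,4aR,7R,8aR)-4-[(1E)-2-(trans-4-formylcyclohexyl)prop-1-en-1-yl]-2-methyl-7-[(2S)-6-methylhept-5-en-2-yl]-1,4,4a,7,8,8a-hexahydronaphthalene-4a-carbaldehyde | CC(C)=CCC[C@H](C)[C@@H]1C=C[C@]2(C=O)[C@@H](CC(C)=C[C@H]2/C=C(\C)[C@H]2CC[C@H](C=O)CC2)C1
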